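The runs were generated by integration with made-up constants; the scatter is artificial.

Of the 3 questions on this flask we commit our own reckoning to the last, the part reacted at the end, which can be counted from two sides.

the same everywhere: left-handed substrate 10 mM; right-handed substrate 10 mM
- Thursday's: coupling partner 12 mM; free catalyst 1 mM; run made earlier
- Tuesday's: coupling partner 12 mM; free catalyst 1.5 mM; run made earlier
- flask: coupling partner 12.0 mM; free catalyst 2.0 mM; time 8.0 d

- Thursday's (time / d: left-handed product / %, right-handed product / %, left-handed substrate / %): 0.417: 4, 10, 43; 0.625: 6, 15, 46; 0.833: 10, 16, 39; 1.25: 13, 18, 38; 2.08: 17, 22, 33; 3.00: 21, 24, 29; 5.00: 27, 28, 25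
- Tuesday's (time / d: left-handed product / %, right-handed product / %, left-handed substrate / %): 0.250: 4, 8, 43; 0.833: 15, 20, 39; 1.25: 14, 23, 34; 2.08: 17, 31, 25; 3.00: 25, 29, 16; 4.00: 27, 30, 19; 5.00: 28, 30, 19

(readings scatter by 2 percentage points)

- free catalyst is single-handed; left-handed substrate and right-handed substrate are mirror images of each other, charged as a racemate, each of them at the stated concentration
- an excess is below zero if the other one leads

1. excess of left-handed product over right-handed product in the product at 20 h
2. excess of left-handed product over right-handed product in the product at 8.0 d
3. part of the left-handed substrate and right-handed substrate charged together that has reacted at 8.0 d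

1. Counting from the product side, and assuming one coupling partner per product, the charges in this flask allow 60.0%, and Tuesday's run, with the same charges of substrates and partner, shows 58.0% of product in its last reading.

2. Counting from the substrate side, and assuming that the two hands go alike, the left-handed substrate peak of that last reading says that 62.0% has reacted, and the two ways differ by 4 percentage points, less than the 4.9 points of scatter on that difference, so that single reading does not part them and we turn to all the readings.

3. To see which way cheats we take the left-handed gap, the left-handed charge less left-handed product and left-handed substrate, and average it over the 7 readings of each run: Thursday's run, with 1 mM of catalyst, gives −0.143%, and Tuesday's run, with 1.5 mM, gives 3.57%. We read this gap as substrate sitting on the catalyst, so the product count is the one that falls short.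

4. We call the catalyst occupancy the substrate of both hands held per catalyst charged; the two gaps together read 54.9%.

5. Our rule adds the held substrate to the partner's allowance, so this flask should reach 65.5% reacted, give or take 2.4 points from the scatter.

The forecast says −17% (−23% to −11%), 0% (−3% to 2%) and 57.5% (55.5% to 60%) for the part reacted, which lies below our figure, on its ground: “12 mM caps conversion at 60%”.

The flask gives −25.9%, −5.54% and 66.1%.

    2 coupling partner → homo dimer (k = 7.70 × 10⁻⁵ /M/s)
    free catalyst + right-handed substrate ⇌ catalyst intermediate B (K = 440 /M, k = 0.390 /M/s)
    free catalyst + left-handed substrate ⇌ catalyst intermediate A (K = 650 /M, k = 0.0140 /M/s)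
    coupling partner ⇌ dormant form (K = 0.600, k = 4.00 × 10⁻⁵ /s)
    coupling partner + catalyst intermediate A → free catalyst + left-handed product (k = 0.0220 /M/s)
    coupling partner + catalyst intermediate B → free catalyst + right-handed product (k = 0.0110 /M/s)

In this flask the coupling partner, the limiting reagent, stands at 0% after 8.00 d, while catalyst intermediate A holds 48.6% of the catalyst and catalyst intermediate B 30.3%. The falling back of catalyst intermediate B to free catalyst and right-handed substrate is the main reason for the excess of −5.54% in this flask at 8.0 d: the same run without that falling back gives −61.3%. The flask stands 6.1 points above the partner's allowance, and our occupancy gave 5.5 points.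

For the neighbour flask with 3.4 mM of free catalyst, the occupancy gives 69.3% reacted; the computed result for that flask is 71.7%.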